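(The numbers in the tables are simulated from invented constants.)

Time wore down the product excess in the beta run: it read 53.4% at 20.0 s and a lower 42.9% at 40.0 s. The scatter gives these two excesses standard deviations of 7.8 percentage points and 4.3 points.

common to all: left-handed substrate 0.40 M; right-handed substrate 0.40 M; racemization catalyst 0.1 mol%; added ligand 1.1 mM
- beta: reagent 6 equiv; run made earlier
- flask: reagent 4.00 equiv; time 4.0 min

- beta (time / s: left-handed product / %, right-handed product / %, left-handed substrate / %): 20.0: 15.8, 4.8, 33.8; 40.0: 25.3, 10.1, 22.9; 50.0: 29.6, 13.0, 19.3; 80.0: 33.6, 22.0, 15.4

(scatter of a reading: 1 percentage point)

- reagent is single-handed; left-handed substrate and right-handed substrate are mirror images of each other, charged as a racemate, each of them at the stated concentration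
- an excess is the difference of the two amounts in percent of their sum
- an excess is below zero if the other one leads
- the handed part of reagent does not stay in what it makes, so the products of the two hands are mirror images too

- excess of left-handed product over right-handed product in the product at 12 s
- excess of left-handed product over right-handed product in the product at 4.0 min
- part of the left-handed substrate and right-handed substrate charged together that has reacted at 4.0 min

I read from these two excesses a washout constant w, here 0.0249 s⁻¹: the first-order rate constant at which excess already in the product is lost while fresh product arrives at a steady source excess s. Then e(t) = s(1 − exp(−wt))/(wt), and the second reading, at twice the time of the first, yields w. I assumed that w holds no reagent term, so the flask's excess at 12 s follows from time.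

Scaling to 12 s multiplies the first reading by 1.10 and the second by 1.36. The first reading plus two deviations bounds ea from above at 75.7%. The second reading less two deviations bounds it from below at 46.7%. I committed to 58.6%.

The forecast gave 53%, 4% and 83%, on this ground: “I assume rates scale with reagent”. Its ea lay inside my bracket, but below my figure.

The flask gave 70.6%, 5.48% and 73.3%, with ea inside the bracket.

    reagent + left-handed substrate → left-handed product (k = 0.0104 L mol⁻¹ s⁻¹)
    reagent + right-handed substrate → right-handed product (k = 8.53 × 10⁻⁴ L mol⁻¹ s⁻¹)
    left-handed substrate + racemization catalyst ⇌ right-handed substrate + racemization catalyst, rate k3*[racemization catalyst]*[left-handed substrate] forward; the back reaction follows from the equilibrium constant (k = 1330 L mol⁻¹ s⁻¹)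
    racemization catalyst + added ligand ⇌ idle complex, settled at all times (K = 79100 L mol⁻¹)
    left-handed product ⇌ right-handed product (k = 0.0140 s⁻¹)

In this flask the forward half-life of left-handed product, 0.83 min, is short against 4.0 min. With the w I read, my factor at 12 s is 0.865, and it holds no reagent term. So my reckoning carries the flask's 70.6% over unchanged to the neighbour flask, with 1.60 equiv of reagent instead of 4.00 equiv, as 70.6% at 12 s. That neighbour flask gave 71.4%, while its conversion at 4.0 min was a lower 42.0%.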